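(Readings and results stem from a simulated flask from invented constants; scatter was added.)

It is easy to count clock time as working time, but the partner in these flasks is fed in. We therefore count the feed at half its length, and working time is clock time less that missing part.

| flask | left-handed substrate | right-handed substrate | partner | free catalyst | remark | time |
|---|---|---|---|---|---|---|
| zeta | 0.35 M | 0.35 M | 0.15 M (fed, over 1.5 h) | 5 mM | run made earlier |  |
| alpha | 0.55 M | 0.55 M | 0.15 M (fed, over 1.5 h) | 5 mM | run made earlier |  |
| eta | 0.25 M | 0.25 M | 0.15 M (fed, over 1.5 h) | 7.5 mM | run made earlier |  |
| flask | 0.25 M | 0.25 M | 0.150 M (fed, over 1.5 h) | 5.0 mM |  | 3.0 h |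

- zeta (time / min: right-handed substrate / %, left-handed substrate / %, left-handed product / %): 8.00: 49.6, 49.9, 0.1; 20.0: 49.7, 50.3, 0; 50.0: 50.1, 49.0, 1.7; 120: 49.7, 44.5, 3.7
- alpha (time / min: right-handed substrate / %, left-handed substrate / %, left-handed product / %): 25.0: 49.4, 50.1, 0.3; 50.0: 49.4, 49.5, 1.1; 80.0: 49.8, 47.8, 1.6; 120: 49.4, 47.4, 3.3
- eta (time / min: right-handed substrate / %, left-handed substrate / %, left-handed product / %): 8.00: 48.8, 49.2, 0.6; 20.0: 49.1, 49.5, 1.2; 50.0: 49.7, 48.4, 0.5; 120: 49.0, 42.8, 8.6

(scatter of a reading: 0.5 percentage points)

* whether the excess of right-handed substrate over left-handed substrate among what is left of the two reaches 95% by 3.0 h (yes / no)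
* the highest excess of right-handed substrate over left-handed substrate among what is left of the two up to 3.0 h

- free catalyst is single-handed; left-handed substrate and right-handed substrate are mirror images of each other, charged as a racemate, each of them at the stated concentration

We read the eta run, whose substrate charge matches this flask. At 120 min it shows 8.6% left-handed product, or 0.0430 M, after 75.0 min of working time on 7.5 mM of free catalyst. That is 4.59 h⁻¹: left-handed product per free catalyst charged, per hour of working time. We call it the working frequency w, a turnover frequency at 0.15 M of partner charged. It is a reading, resting on a product value with a scatter of 0.5 percentage points, and we carry it to this flask by assuming that the rate is proportional to the free catalyst charged.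

Now we draw this flask. Let x be the left-handed substrate reacted. The right-handed readings stand flat, so we take the excess as x over the sum of c(left-handed substrate) and c(right-handed substrate). In our reckoning the curve leaves zero with a flat slope and bends upward while the feed runs. The knee comes at 1.5 h, with x at 0.0172 M and the excess at 3.56%. After that x climbs straight, at 0.0229 M h⁻¹. At 3.0 h, working time is 2.25 h, x is 0.0516 M, and the excess is 11.5%, still rising, so that is our top. If each product takes one partner and the right-handed substrate stays flat, 95% needs 0.244 M reacted, more than the 0.150 M charged. Our answer is no.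

The forecast answers no and gives 11% as the top, reading the runs as “near zero order in substrate”. Our top is higher than its figure.

This flask gives no and a top of 8.90%. At 3.00 h it holds 9.04% left-handed product and 67% of its partner charge. Reckoned on this product and the same working time, w for this flask comes to 4.02 h⁻¹.

    partner + catalyst intermediate B → free catalyst + right-handed product (k = 0.100 M⁻¹ min⁻¹)
    free catalyst + right-handed substrate ⇌ catalyst intermediate B (K = 9.30 M⁻¹, k = 80.0 M⁻¹ min⁻¹)
    free catalyst → spent catalyst (k = 0.00190 min⁻¹)
    2 free catalyst ⇌ resting dimer, settled at all times (K = 130 M⁻¹)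
    free catalyst + left-handed substrate ⇌ catalyst intermediate A (K = 4.80 M⁻¹, k = 17.0 M⁻¹ min⁻¹)
    partner + catalyst intermediate A → free catalyst + left-handed product (k = 2.60 M⁻¹ min⁻¹)

In the neighbour flask with 0.0013 M of free catalyst, our w gives x of 0.0134 M at 3.0 h, so an excess of 2.76%. The computed top there is 2.73%.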